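Corymbosin's A ring (C4a, C5, C6, C7, C8, C8a) is a phloroglucinol that carries the C4 carbonyl on C4a, the signature of a cyclised triketide. Everything rests on cutting the C4a–C8a bond. An open-chain cinnamoyl 3,5,7-triketo methyl ester, made by acylating the trianion of methyl 3,5-dioxohexanoate with a trimethoxycinnamoyl Weinreb amide, is closed by a base-mediated intramolecular Claisen condensation. That single operation forges the carbocycle, aromatises it and delivers the 2',4',6'-trihydroxychalcone already bearing its three phenolic oxygens. Iodine in DMSO then builds the pyranone, and methylation of the non-chelated 7-OH completes the target.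

Key step: step 4

Remark on the chemistry: the target has no stereocentre and no stereogenic axis, so there is no enantiomer to control. The only stereo-element handled is the E double bond of the cinnamoyl unit, which disappears when the flavone forms.

Step 1
Reactants: 1 dehydroacetic acid (3-acetyl-4-hydroxy-6-methyl-2H-pyran-2-one)
Product: 2 methyl 3,5-dioxohexanoate
Conditions: Mg(OMe)2 (ca. 2.5 equiv, commercial solution), MeOH, reflux; then cold aq. HCl, extraction, distillation
Reagents that add atoms: magnesium methoxide, C[O-].C[O-].[Mg+2] (supplies the ester methoxy group; the solvent methanol, CO, is the equivalent source)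
Why: Methoxide opens the lactone and a retro-Claisen cleavage expels the 3-acetyl group as methyl acetate, while magnesium chelation of the resulting diketo ester shields it from further cleavage; this is the established methanolysis–deacetylation of dehydroacetic acid.

Step 2
Reactants: 3 (E)-3,4,5-trimethoxycinnamic acid
Product: 5 (E)-N-methoxy-N-methyl-3-(3,4,5-trimethoxyphenyl)prop-2-enamide, via acyl imidazolide 4 (not isolated)
Conditions: CDI (1.1 equiv), CH2Cl2, rt; then MeNH(OMe)·HCl (1.2 equiv), rt
Reagents that add atoms: N,O-dimethylhydroxylamine hydrochloride, CNOC.Cl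
Why: CDI-mediated Weinreb amide formation through the acyl imidazolide is routine for cinnamic acids, the liberated imidazole takes up the HCl, and neither the E alkene nor the aryl methyl ethers are affected.

Step 3
Reactants: 2 methyl 3,5-dioxohexanoate; 5 (E)-N-methoxy-N-methyl-3-(3,4,5-trimethoxyphenyl)prop-2-enamide
Product: 7 methyl (E)-3,5,7-trioxo-9-(3,4,5-trimethoxyphenyl)non-8-enoate, via hemiaminal adduct 6 (not isolated)
Conditions: 2, LDA (3.3 equiv), THF, −78 → 0 °C; then 5 (0.9 equiv), −78 → 0 °C; cold aq. HCl to pH 3–4; crude product used without chromatography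
Reagents that add atoms: none
Why: Triple deprotonation of 2 places the most reactive carbanion on the terminal methyl carbon, which undergoes a Claisen-type acylation by 1,2-addition to the Weinreb amide; the lithium-chelated tetrahedral adduct 6 should persist until the acidic quench, so the acidic triketo ester never meets unreacted trianion (no proton-transfer quench, no Michael addition to the enone), and the E geometry is inherited from 5.

Step 4
Reactants: 7 methyl (E)-3,5,7-trioxo-9-(3,4,5-trimethoxyphenyl)non-8-enoate
Product: 9 (E)-2',4',6'-trihydroxy-3,4,5-trimethoxychalcone, via cyclohexanetrione 8 (not isolated)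
Conditions: KOH (ca. 8 equiv), MeOH, 0 °C → rt, Ar; then cold 1 M HCl to pH 3, extraction
Reagents that add atoms: none
Why: Excess methanolic base converts 7 into its polyenolate, so C3, C5 and C7 are masked as enolates and the C1 methyl ester is the only electrophile left; C6, the central carbon of the C5/C7 diketonate, adds to C1, methoxide is expelled, and the 2-acylcyclohexane-1,3,5-trione 8 enolises at once to the phloroglucinol phenoxide of 9, creating the C4a–C8a bond of the future flavone. The closest known reaction type is the biomimetic intramolecular Claisen (Dieckmann-type) cyclisation of 3,5,7-triketo esters to acylphloroglucinols, the laboratory counterpart of chalcone synthase. The carbocyclic A ring (C1–C6 of 7) is closed in a 6-exo-trig mode, the attacked ester C=O lying outside the new six-membered ring. No stereocentre is created and the E alkene is not touched. The selectivity needed is C6→C1 Claisen closure over C2→C7 aldol closure (which would lead to a styryl resorcylate) and over O-acylation to a 4-hydroxy-2-pyranone: full enolisation and conjugation with the electron-rich styryl group make C7 a poor acceptor, lactonisation is reversed by methanolysis, aromatisation to the phenoxide makes the C-acylation irreversible, and the methyl ester matched to methanol rules out ester scrambling. On acidification part of 9 may close to its flavanone isomer 10; the crude material is taken on as obtained because both converge on 12 in step 5.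

Step 5
Reactants: 9 (E)-2',4',6'-trihydroxy-3,4,5-trimethoxychalcone
Product: 12 5,7-dihydroxy-2-(3,4,5-trimethoxyphenyl)-4H-chromen-4-one, via flavanone 10 (not isolated), via 3-iodoflavanone 11 (not isolated)
Conditions: I2 (10 mol%), DMSO, 120 °C; aq. Na2S2O3 work-up, precipitation from water
Reagents that add atoms: none
Why: The 2'-hydroxychalcone closes by 6-endo-trig oxa-Michael addition to flavanone 10, which is iodinated at C3 through its enol and loses HI to give the aromatic pyranone while DMSO reoxidises HI to I2 (iodine/DMSO oxidative cyclisation of 2'-hydroxychalcones); the two ortho hydroxyls of 9 are equivalent, so only one flavone can form, and the C2/C3 stereocentres of the intermediates are erased.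

Step 6
Reactants: 12 5,7-dihydroxy-2-(3,4,5-trimethoxyphenyl)-4H-chromen-4-one
Product: 13 corymbosin (5-hydroxy-7-methoxy-2-(3,4,5-trimethoxyphenyl)-4H-chromen-4-one)
Conditions: MeI (1.1 equiv), K2CO3 (1.2 equiv), acetone, rt → 40 °C
Reagents that add atoms: iodomethane, CI
Why: The 7-OH, para to the pyranone carbonyl, is the most acidic and most nucleophilic phenol, whereas the 5-OH is locked in a hydrogen bond to the C4 carbonyl, so a Williamson etherification with about one equivalent of iodomethane and a weak base should alkylate O7 selectively, as is standard for 5,7-dihydroxyflavones.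

Compound list
1 | dehydroacetic acid (3-acetyl-4-hydroxy-6-methyl-2H-pyran-2-one) | CC(=O)C1=C(O)C=C(C)OC1=O | starting material
2 | methyl 3,5-dioxohexanoate | COC(=O)CC(=O)CC(C)=O | intermediate
3 | (E)-3,4,5-trimethoxycinnamic acid | COc1cc(/C=C/C(=O)O)cc(OC)c1OC | starting material
4 | (E)-1-(1H-imidazol-1-yl)-3-(3,4,5-trimethoxyphenyl)prop-2-en-1-one (acyl imidazolide) | COc1cc(/C=C/C(=O)n2ccnc2)cc(OC)c1OC | intermediate (not isolated)
5 | (E)-N-methoxy-N-methyl-3-(3,4,5-trimethoxyphenyl)prop-2-enamide | COc1cc(/C=C/C(=O)N(C)OC)cc(OC)c1OC | intermediate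
6 | methyl (E)-7-hydroxy-7-[methoxy(methyl)amino]-3,5-dioxo-9-(3,4,5-trimethoxyphenyl)non-8-enoate (tetrahedral adduct, present as its lithium chelate, drawn O-protonated, racemic at C7) | COC(=O)CC(=O)CC(=O)CC(O)(/C=C/c1cc(OC)c(OC)c(OC)c1)N(C)OC | intermediate (not isolated)
7 | methyl (E)-3,5,7-trioxo-9-(3,4,5-trimethoxyphenyl)non-8-enoate (enol tautomers in practice) | COC(=O)CC(=O)CC(=O)CC(=O)/C=C/c1cc(OC)c(OC)c(OC)c1 | intermediate
8 | 2-[(E)-3-(3,4,5-trimethoxyphenyl)prop-2-enoyl]cyclohexane-1,3,5-trione | O=C(/C=C/c1cc(OC)c(OC)c(OC)c1)C1C(=O)CC(=O)CC1=O | intermediate (not isolated)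
9 | (E)-2',4',6'-trihydroxy-3,4,5-trimethoxychalcone, i.e. (E)-1-(2,4,6-trihydroxyphenyl)-3-(3,4,5-trimethoxyphenyl)prop-2-en-1-one | O=C(/C=C/c1cc(OC)c(OC)c(OC)c1)c1c(O)cc(O)cc1O | intermediate
10 | 5,7-dihydroxy-2-(3,4,5-trimethoxyphenyl)chroman-4-one (flavanone, racemic) | COc1cc(C2CC(=O)c3c(O)cc(O)cc3O2)cc(OC)c1OC | intermediate (not isolated)
11 | 5,7-dihydroxy-3-iodo-2-(3,4,5-trimethoxyphenyl)chroman-4-one (racemic, relative configuration not defined) | COc1cc(C2Oc3cc(O)cc(O)c3C(=O)C2I)cc(OC)c1OC | intermediate (not isolated)
12 | 5,7-dihydroxy-2-(3,4,5-trimethoxyphenyl)-4H-chromen-4-one (5,7-dihydroxy-3',4',5'-trimethoxyflavone) | COc1cc(-c2cc(=O)c3c(O)cc(O)cc3o2)cc(OC)c1OC | intermediate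
13 | corymbosin, 5-hydroxy-7-methoxy-2-(3,4,5-trimethoxyphenyl)-4H-chromen-4-one | COc1cc(O)c2c(=O)cc(-c3cc(OC)c(OC)c(OC)c3)oc2c1 | target

Total step count: 6. Longest linear sequence: 5 steps (step 1 or step 2, then steps 3, 4, 5 and 6).

Steps most likely to fail

Step 4 (key step). Aldol closure of C2 onto C7, lactonisation to a pyranone, or base-induced retro-Claisen cleavage of the chain may outrun the C-acylation. The fallback sets out from 5 and comes back at 9, with the A ring bought and not built. Phloroglucinol is protected (MOMCl, i-Pr2NEt, CH2Cl2) as 1,3,5-tris(methoxymethoxy)benzene F1, which is lithiated between two MOM ethers (n-BuLi, THF, 0 °C, directed ortho-metalation). The aryllithium adds 1,2 to Weinreb amide 5 to give (E)-1-[2,4,6-tris(methoxymethoxy)phenyl]-3-(3,4,5-trimethoxyphenyl)prop-2-en-1-one F2. Acidic methanolysis (HCl, MeOH, 50 °C) removes the three MOM groups and should give 9, possibly with some 10, which re-enters at step 5.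

Step 3. Incomplete trianion formation, conjugate addition of the carbanion to the cinnamoyl acceptor, or base-induced loss of the N-methoxy group of the amide may erode the acylation. The fallback sets out from 5 and comes back at 7, delivering the triketo ester under neutral conditions. Commercial 2,2,6-trimethyl-4H-1,3-dioxin-4-one is γ-acetylated through its lithium dienolate (LiHMDS, THF, −78 °C; AcCl) to 2,2-dimethyl-6-(2-oxopropyl)-4H-1,3-dioxin-4-one F3. Its dianion (LDA, 2 equiv, THF, −78 °C) is acylated at the terminal methyl by 5 to give 2,2-dimethyl-6-[(E)-2,4-dioxo-6-(3,4,5-trimethoxyphenyl)hex-5-en-1-yl]-4H-1,3-dioxin-4-one F4. Heating F4 in toluene/MeOH (100–110 °C) releases acetone by retro-[4+2] fragmentation, and methanol traps the acylketene to give 7.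

Step 5. Electrophilic iodination of the electron-rich phloroglucinol ring at C6/C8 may compete, or the dehydrogenation may stall after ring closure. The fallback sets out from 9 and comes back at 12. NaOAc in refluxing EtOH isomerises 9 completely to flavanone 10, which is isolated this time. Ac2O/pyridine converts 10 into 5,7-diacetoxy-2-(3,4,5-trimethoxyphenyl)chroman-4-one F5, which deactivates the A ring. DDQ in refluxing dioxane dehydrogenates C2–C3 to give 5,7-diacetoxy-2-(3,4,5-trimethoxyphenyl)-4H-chromen-4-one F6. K2CO3 in MeOH at rt removes both acetates to give 12.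

Further compounds
F1 | step 4 | 1,3,5-tris(methoxymethoxy)benzene | COCOc1cc(OCOC)cc(OCOC)c1
F2 | step 4 | (E)-1-[2,4,6-tris(methoxymethoxy)phenyl]-3-(3,4,5-trimethoxyphenyl)prop-2-en-1-one | COCOc1cc(OCOC)c(C(=O)/C=C/c2cc(OC)c(OC)c(OC)c2)c(OCOC)c1
F3 | step 3 | 2,2-dimethyl-6-(2-oxopropyl)-4H-1,3-dioxin-4-one | CC(=O)CC1=CC(=O)OC(C)(C)O1
F4 | step 3 | 2,2-dimethyl-6-[(E)-2,4-dioxo-6-(3,4,5-trimethoxyphenyl)hex-5-en-1-yl]-4H-1,3-dioxin-4-one | CC1(C)OC(=O)C=C(CC(=O)CC(=O)/C=C/c2cc(OC)c(OC)c(OC)c2)O1
F5 | step 5 | 5,7-diacetoxy-2-(3,4,5-trimethoxyphenyl)chroman-4-one (racemic) | COc1cc(C2CC(=O)c3c(OC(C)=O)cc(OC(C)=O)cc3O2)cc(OC)c1OC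
F6 | step 5 | 5,7-diacetoxy-2-(3,4,5-trimethoxyphenyl)-4H-chromen-4-one | COc1cc(-c2cc(=O)c3c(OC(C)=O)cc(OC(C)=O)cc3o2)cc(OC)c1OC
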